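## Structural features

Numbering used throughout: C1, C2, C3 are the three CH–O carbons, C4 the quaternary C–Me, C4–C5–C6–C7 the cyclobutane, C8 the ketone, C9 the CH2, C10 the CH–Me and C11 the CMe2 carbon.

The target is a tricycle. A cyclohexanone (C5–C6–C7–C8–C9–C10) is bridged across C5/C7 by C4, giving a bicyclo[3.1.1]heptan-2-one, and a seven-membered ring (C1–C2–C3–C4–C5–C6–C11) shares the C4–C5–C6 edge of the cyclobutane. Eight stereocentres are present: the contiguous carbinols C1, C2 and C3, the quaternary C4, the cyclobutane methines C5, C6 and C7, and C10. C2–O and C3–O are cis on the seven-membered ring and C1–O is trans to them. On the cyclobutane, C3 and C11 sit 1,3-cis on the face remote from the C8–C10 bridge, while the C4 methyl points over that bridge and the C10 methyl points towards C6.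

The fragile groups are the two angelates, which are Z-enoates that isomerise to tiglates with base, nucleophiles or heat and that accept radicals and hydrogen atoms. The acetate sits between two acyloxy groups and can migrate, and the cyclobutane is strained. The real difficulty is the crowding around the cyclobutane (C4, C5, C6, C7), with two quaternary carbons (C4 and C11) each next to a hindered carbinol, and the need to tell three neighbouring hydroxyls apart.

The key step exploits the fact that C11 is a CMe2 carbon between C6 and the carbinol C1. That is the pattern left when a hydrogen atom is added to an isopropenyl group on C6 and the resulting tertiary radical is joined to an aldehyde carbon. The cis-1,3 arrangement of C3 and C11 on the cyclobutane, together with a cis-fused C2/C3 dioxolane, brings C1 within reach of C11.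

## Logic of the disconnections

**Acyl–oxygen bonds (28 → 27 + 24 → 26 → 25 → 23 + 24).** The three ester bonds at C3, C2 and C1 are cut first, together with the two ketals. The angelates cannot survive a radical or hydride step, so they go on last. This leaves 23, which already holds every ring and all eight stereocentres. The forward demand is an acylation order: C1 while C2/C3 are tied in the dioxolane, then C2 in preference to the neopentyl C3, then C3 without moving the C2 acetate.

**C1–C11 (23 → 22).** This cut removes the seven-membered ring, one quaternary carbon and the C1 stereocentre, leaving a bicycle with one side chain. The forward step must place a hydrogen atom on the only alkene in the Markovnikov sense, close the 7-exo ring faster than the radical is reduced, and present the correct aldehyde face.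

**C1 oxidation level and dioxolane (22 → 21 → 20).** The epimerisable cis-dioxolane aldehyde is unmasked only in the last step before the closure. The gain is a stable ester–diol, 20. The demand is that the C2/C3 diol is the anti (erythro) one, because only that gives the cis-dioxolane.

**C2–C3 (20 → 19 → 17 + 18).** Both carbinol centres are set in one reagent-controlled aldol next to the quaternary C4. Because C2–O and C3–O are cis on the ring, the open-chain relationship is anti, so the aldol must be anti-selective; a syn aldol would give the trans-dioxolane and the wrong diastereomer. The gain is 17, which has no oxygen stereocentres. The demand is an anti-selective aldol that needs no Lewis acid, since the C3 aldehyde lies next to the isopropenyl group and could undergo a carbonyl-ene reaction.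

**C3 oxidation level, C8 ketal and the C10–CH3 bond (17 → 16 → 15 → 14 → 12).** The aldehyde is traced to a nitrile and the C10 methyl is cut to give the bridged enone 14. Its two faces differ sharply (C4 methyl over one, C6 hydrogen over the other), so the methyl can be delivered with confidence. The gain is 12, with no C10 stereocentre. The demand is a deprotection/reprotection of C8 around the enone chemistry.

**C4–C7 (12 → 11 → 10 → 9).** The cyclobutane is opened at the bond between the nitrile-bearing quaternary carbon and C7. The forward step is an SN2 closure by a nitrile-stabilised carbanion, which creates the quaternary centre and sets C7 by inversion. The gain is a monocyclic cyclohexane, 9. The demand is a leaving group on C7 trans to the C5 arm, the isopropenyl group cis to that arm, and the nitrile (not the methyl) ending on the isopropenyl side of C4.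

**C6–isopropenyl (9 → 7 + 8, and 7 → 6).** The isopropenyl group is removed as a Grignard reagent and the C7 hydroxyl is traced to an epoxide. A conjugate addition to an enone would place the isopropenyl group trans to a C5 substituent; anti opening of an epoxide that is itself trans to the C5 arm places it cis. The gain is that C6 and C7 both disappear. The demand is face selectivity in the epoxidation and attack at C6 rather than C7.

**C4–C5 (6 → 5 → 3 + 4, and 3 → 2 → 1).** The C5 arm is cut as a soft carbon acid in an allylic substitution with net retention, and the single remaining stereocentre is traced to an enantioselective ketone reduction. The gain is an achiral, purchasable enone ketal, 1. The demand is high enantioselectivity in one step, since every later centre is relayed from C5.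

## Other disconnections considered

**Alternative 1:** Transannular Ireland–Claisen ring contraction.
- **Cut:** the cyclobutane bond C4–C7, traded for a C2–O lactone bond, with the alkene moving from C3=C4 to C2=C3.
- **Forward key step:** a bridged unsaturated lactone (acyl carbon C8, ring oxygen on C2) is converted to its silyl ketene acetal, which rearranges through the six-atom array C7=C8–O–C2–C3=C4 to the bicyclo[4.1.1]octene acid A1.
- **In favour:** the step is concerted and stereospecific, and the C2 carbinol configuration is relayed to C4 and C7 in one event. A1 already contains the seven-membered ring with the CMe2 carbon, the cyclobutane and the C1 oxygen as a differentiated ether.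
- **Against:** A1 has no cyclohexanone; C8 is an acid and C10 a silyloxymethyl arm, so the ring and the C10 methyl stereocentre must be built afterwards. The C2/C3 diol must be added to a hindered bridged cycloheptene between two quaternary carbons, with uncertain face selectivity. The bridged lactone precursor is itself long to make.
- **Comparison:**
  - Structure: A1 holds five of the eight stereocentres and two of the three rings, whereas 23 holds all of both.
  - Mechanism: the alternative is the better of the two, being a precedented sigmatropic reaction class rather than an unprecedented radical closure.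
  - Step economy: worse, because a ring annulation, a methyl stereocentre and a dihydroxylation all follow the key step.

**Alternative 2:** Norcaranyl-to-norpinyl cation ring expansion with enol ether capture.
- **Cut:** C5–C6 and C3–C4.
- **Forward key step:** Me3SiOTf ionises a C5 acetate next to a cyclopropane (C4, C6, C7) in a bicyclo[4.1.0]heptane. C6 migrates from C4 to C5, and the tertiary cation at C4 is trapped by the carbon C3 of a tethered silyl enol ether, giving A2.
- **In favour:** two C–C bonds, the cyclobutane, the seven-membered ring and the quaternary C4 form in one operation, and the capture of a tertiary cation by an enol ether is irreversible. In bonds and rings formed per step the alternative is the better.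
- **Against:** cyclopropylcarbinyl, cyclobutyl and homoallyl cations interconvert, so ring-opened and eliminated products compete with a slow seven-membered closure. The Lewis acid also threatens the C8 ketal. A2 has C2 as a ketone and no oxygen at C3, so a neopentyl α-oxidation and a stereoselective reduction remain.
- **Comparison:**
  - Structure: A2 holds the whole carbon skeleton and six stereocentres but only one of the three carbinol centres; 23 has all three, set under reagent control before ring closure.
  - Mechanism: a cation cascade with several escape channels, against a radical closure with essentially one (premature reduction).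
  - Step economy: about equal overall; the shorter route to the tricycle is offset by a longer oxygenation endgame.

**Alternative 3:** Radical relay annulation across a bicyclobutane central bond.
- **Cut:** C6–C11 and C3–C4.
- **Forward key step:** under tris(trimethylsilyl)silane chain conditions, a tertiary α-keto radical at C11 (from a bromo enone) adds to bridgehead C6 of a bicyclo[1.1.0]butane. The central C4–C6 bond breaks, and the tertiary cyclobutyl radical at C4 closes on the enone terminus C3, giving A3.
- **In favour:** it is convergent, strain release makes the first addition irreversible, and both radical additions are polarity-matched. On driving force and convergence the alternative is the better; the chosen closure onto an aldehyde is reversible.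
- **Against:** A3 has no oxygen at C2 or C3 and a ketone at C1. All three carbinol centres would have to be introduced on the finished, crowded tricycle (dehydrogenation, cis-dihydroxylation, reduction) under substrate control only. The enantiopure, acid-labile bicyclobutane carrying the C4 methyl, the C10 methyl and the C8 ketal is a demanding substrate. The configuration at C6 and the competition of a seven-membered closure with hydrogen transfer from the silane are both open.
- **Comparison:**
  - Structure: A3 holds the full skeleton and five stereocentres but none of C1–C3.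
  - Mechanism: the alternative is the better.
  - Step economy: equal or better up to the tricycle, worse afterwards; overall the chosen plan is preferred because C1–C3 are secured earlier.

Key step: step 18

Remarks on the chemistry (assumptions):
- The facial sense of 18 is taken to be aldehyde approach anti to the axial methoxy group on the ring carbon next to the ether oxygen, and that of the oxazaborolidine to be the alkenyl arm acting as the large group. If either sense were the opposite, the enantiomeric reagent would be used.
- Compounds 1, 4, 8, 18 and 24 are taken to be purchasable.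
- "Bc" in names stands for the 4,6-dimethyl-7-(prop-1-en-2-yl)spiro[bicyclo[3.1.1]heptane-2,2'-[1,3]dioxolan]-6-yl group, configured as in 16.

Step 1
Reactants: 1 1,4-dioxaspiro[4.5]dec-6-en-8-one
Product: 2 (8S)-1,4-dioxaspiro[4.5]dec-6-en-8-ol
Conditions: (R)-Me-CBS oxazaborolidine (10 mol%), catecholborane (1.5 equiv), toluene, −78 °C; then MeOH, aq. NaOH
Reagents that add atoms: none
Why: Corey–Bakshi–Shibata reduction; the alkenyl arm carrying the quaternary ketal carbon acts as the large group, so hydride is delivered to one carbonyl face and the carbinol (future C5) is set as S, which fixes the absolute configuration of the route; catecholborane at low temperature avoids 1,4-reduction and hydroboration.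

Step 2
Reactants: 2 (8S)-1,4-dioxaspiro[4.5]dec-6-en-8-ol
Product: 3 methyl (8S)-1,4-dioxaspiro[4.5]dec-6-en-8-yl carbonate
Conditions: ClCO2Me, pyridine, DMAP (cat.), CH2Cl2, 0 °C
Reagents that add atoms: methyl chloroformate, COC(=O)Cl
Why: Acylation of a secondary allylic alcohol without touching the stereocentre; the carbonate ionises under neutral conditions and releases methoxide as the base for step 3.

Step 3
Reactants: 3 methyl (8S)-1,4-dioxaspiro[4.5]dec-6-en-8-yl carbonate; 4 ethyl 2-cyanopropanoate
Product: 5 ethyl 2-cyano-2-[(8S)-1,4-dioxaspiro[4.5]dec-6-en-8-yl]propanoate (both epimers at the quaternary carbon)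
Conditions: Pd(PPh3)4 (5 mol%), THF, 50 °C
Reagents that add atoms: none
Why: Tsuji–Trost allylic alkylation with a soft carbon acid; ionisation with inversion and attack anti to palladium give net retention, and the nucleophile takes the allyl terminus remote from the quaternary ketal carbon, so the C4–C5 bond stands where the oxygen stood and the alkene stays at C6=C7.

Step 4
Reactants: 5 ethyl 2-cyano-2-[(8S)-1,4-dioxaspiro[4.5]dec-6-en-8-yl]propanoate
Product: 6 2-[(8S)-1,4-dioxaspiro[4.5]dec-6-en-8-yl]propanenitrile (both epimers at the nitrile α-carbon)
Conditions: LiCl, H2O, DMSO, 140 °C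
Reagents that add atoms: none
Why: Krapcho dealkoxycarbonylation of an α-cyano ester; the ring stereocentre is not involved, and the C4 epimer mixture is erased later when C4 becomes a carbanion.

Step 5
Reactants: 6 2-[(8S)-1,4-dioxaspiro[4.5]dec-6-en-8-yl]propanenitrile
Product: 7 2-[6,7-epoxy-1,4-dioxaspiro[4.5]decan-8-yl]propanenitrile, oxirane on the ring face opposite to the cyanoethyl group (C6–C7 epoxide in target numbering)
Conditions: 3-ClC6H4CO3H, NaHCO3, CH2Cl2, 0 °C → 25 °C
Reagents that add atoms: 3-chloroperoxybenzoic acid, OOC(=O)c1cccc(Cl)c1
Why: Prilezhaev epoxidation of the only alkene; the peracid should approach the face opposite to the branched allylic substituent on C5, which places the oxirane trans to the side chain as the two later inversions require.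

Step 6
Reactants: 7 trans-epoxide of 6; 8 isopropenylmagnesium bromide
Product: 9 2-[6-hydroxy-7-(prop-1-en-2-yl)-1,4-dioxaspiro[4.5]decan-8-yl]propanenitrile (isopropenyl cis to the cyanoethyl group, hydroxyl trans to both)
Conditions: 8 (3 equiv), CuI (20 mol%), THF, −30 °C → 0 °C; aq. NH4Cl
Reagents that add atoms: none
Why: Copper-catalysed Grignard opening of an epoxide (SN2, trans-diaxial, Fürst–Plattner); C7 is shielded and inductively deactivated by the adjacent ketal carbon, so attack goes to C6 with inversion, putting the isopropenyl group cis to the C5 arm and the C7 hydroxyl trans to both.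

Step 7
Reactants: 9 hydroxy nitrile
Product: 10 4-methylbenzenesulfonate of 9 at the C7 hydroxyl
Conditions: TsCl, Et3N, Me3N·HCl (cat.), CH2Cl2, 0 °C → 25 °C
Reagents that add atoms: 4-methylbenzenesulfonyl chloride, Cc1ccc(cc1)S(Cl)(=O)=O
Why: Sulfonylation with retention at C7; a tosylate is preferred to a mesylate because it has no acidic α-hydrogen to compete with the nitrile in step 8.

Step 8
Reactants: 10 tosylate
Product: 11 6-methyl-7-(prop-1-en-2-yl)spiro[bicyclo[3.1.1]heptane-2,2'-[1,3]dioxolane]-6-carbonitrile (nitrile and isopropenyl both on the cyclobutane face remote from the three-carbon bridge)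
Conditions: KN(SiMe3)2 (1.3 equiv), THF, −78 °C → 45 °C
Reagents that add atoms: none
Why: Intramolecular alkylation of a nitrile-stabilised carbanion (4-exo-tet); the carbanion on the axial C5 arm attacks C7 opposite to the equatorial tosylate (inversion), forcing the C4 bridge cis to the isopropenyl group, and the slim nitrile rather than the methyl takes the position 1,3-syn to the isopropenyl group; no hydrogen is anti-periplanar to the tosylate, so E2 loss is geometrically disfavoured.

Step 9
Reactants: 11 bicyclic nitrile ketal
Product: 12 6-methyl-2-oxo-7-(prop-1-en-2-yl)bicyclo[3.1.1]heptane-6-carbonitrile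
Conditions: PPTS, acetone/H2O (10:1), 60 °C
Reagents that add atoms: water, O
Why: Acid-catalysed ketal hydrolysis to free C8 for enone chemistry; C7 is a bridgehead and cannot enolise, so no stereocentre is at risk.

Step 10
Reactants: 12 bicyclic keto nitrile
Product: 14 6-methyl-2-oxo-7-(prop-1-en-2-yl)bicyclo[3.1.1]hept-3-ene-6-carbonitrile, via trimethylsilyl enol ether 13 (not isolated)
Conditions: LiN(i-Pr)2, Me3SiCl, THF, −78 °C; then Pd(OAc)2 (1.1 equiv), MeCN, 25 °C
Reagents that add atoms: none
Why: Saegusa–Ito dehydrogenation; only C9 can be deprotonated because C7 is a bridgehead, so the C8(=O)–C9=C10 enone forms regiospecifically.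

Step 11
Reactants: 14 bridged enone nitrile
Product: 15 4,6-dimethyl-2-oxo-7-(prop-1-en-2-yl)bicyclo[3.1.1]heptane-6-carbonitrile (C10 methyl on the side of the isopropenyl-bearing bridge)
Conditions: Me2CuLi (from MeLi and CuI, 2 equiv), Et2O, −78 °C → −30 °C; aq. NH4Cl
Reagents that add atoms: lithium dimethylcuprate, [Li+].C[Cu-]C
Why: Conjugate addition of a Gilman cuprate to a bridged enone; the enone face under the C4 bridge is blocked by the C4 methyl that points over the three-carbon bridge, while the face under the C6 bridge carries only hydrogen, so the methyl enters from the C6 side and C10 is set trans to C4.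

Step 12
Reactants: 15 methylated keto nitrile
Product: 16 4,6-dimethyl-7-(prop-1-en-2-yl)spiro[bicyclo[3.1.1]heptane-2,2'-[1,3]dioxolane]-6-carbonitrile
Conditions: (Me3SiOCH2)2, Me3SiOTf (5 mol%), CH2Cl2, −78 °C → −20 °C; pyridine
Reagents that add atoms: 1,2-bis(trimethylsilyloxy)ethane, C[Si](C)(C)OCCO[Si](C)(C)C
Why: Silyl-transfer ketalisation under aprotic, cold conditions re-protects C8 before hydride and enolate chemistry without exposing the isopropenyl group to protic acid.

Step 13
Reactants: 16 nitrile ketal
Product: 17 Bc-carbaldehyde (the C3 aldehyde)
Conditions: i-Bu2AlH (1.5 equiv), toluene, −78 °C → −40 °C; then aq. KNaC4H4O6, pH 5, 0 °C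
Reagents that add atoms: water, O
Why: Partial reduction of a nitrile to the aldimine and hydrolysis; the tertiary nitrile cannot epimerise, and the aldehyde is used at once and kept from Lewis acids, which could trigger a carbonyl-ene reaction with the neighbouring isopropenyl group.

Step 14
Reactants: 17 Bc-carbaldehyde; 18 (5R,6R)-5,6-dimethoxy-5,6-dimethyl-1,4-dioxan-2-one
Product: 19 (3S,5R,6R)-3-[(S)-hydroxy(Bc)methyl]-5,6-dimethoxy-5,6-dimethyl-1,4-dioxan-2-one
Conditions: 18, LiN(SiMe3)2, THF, −78 °C; then 17, −78 °C; AcOH
Reagents that add atoms: none
Why: Lithium enolate aldol through a closed Zimmerman–Traxler transition state; the ring locks the enolate in the E(O) geometry, which gives the anti adduct, and the aldehyde approaches the enolate face away from the axial methoxy group, setting C2 and C3 as S,S; no external Lewis acid is present.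

Step 15
Reactants: 19 aldol adduct
Product: 20 methyl (2S,3S)-2,3-dihydroxy-3-(Bc)propanoate
Conditions: Me3SiCl (10 mol%), MeOH, 0 °C → 25 °C; NaHCO3
Reagents that add atoms: methanol, CO
Why: Acid-catalysed transacetalisation and lactone methanolysis release the anti diol as its methyl ester without touching a stereocentre; catalytic acid and short exposure are chosen to spare the C8 dioxolane.

Step 16
Reactants: 20 anti diol ester
Product: 21 methyl (4S,5S)-2,2-dimethyl-5-(Bc)-1,3-dioxolane-4-carboxylate (cis)
Conditions: Me2C(OMe)2, PPTS (cat.), CH2Cl2, 25 °C
Reagents that add atoms: 2,2-dimethoxypropane, COC(C)(C)OC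
Why: Acetonide formation from a 1,2-diol; the anti diol gives the cis-4,5-disubstituted dioxolane that later holds C1 on the same side as C4.

Step 17
Reactants: 21 cis-dioxolane ester
Product: 22 (4S,5S)-2,2-dimethyl-5-(Bc)-1,3-dioxolane-4-carbaldehyde (cis; the C1 aldehyde with C6 isopropenyl)
Conditions: i-Bu2AlH (1.1 equiv), CH2Cl2, −78 °C; MeOH, aq. KNaC4H4O6
Reagents that add atoms: none
Why: Partial reduction of an α-alkoxy ester through the stable tetrahedral aluminium acetal; cold, non-basic work-up and immediate use prevent epimerisation of the cis-dioxolane aldehyde at C2.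

Step 18
Reactants: 22 cis-dioxolane aldehyde
Product: 23 tricyclic C1 alcohol with C2/C3 acetonide and C8 ethylene ketal (C1–OH trans to the C2 oxygen)
Conditions: Fe(acac)3 (30 mol%), PhSiH3 (3 equiv, slow addition), EtOH (0.01 M), 60 °C, argon
Reagents that add atoms: none
Why: Proposed new method: an iron hydride formed from Fe(acac)3, PhSiH3 and ethanol transfers a hydrogen atom to the CH2 terminus of the isopropenyl group, which makes the second methyl group and a tertiary radical at C11; this nucleophilic radical adds to the aldehyde carbon C1, and the alkoxy radical is reduced by divalent iron and protonated by ethanol. The closest known reaction type is the Fe(acac)3/PhSiH3 radical cyclisation of alkenes onto ketones, together with hydrogen-atom-transfer Giese closures that form quaternary carbons; the extension is to an aldehyde acceptor and a seven-membered ring. The ring closes in the 7-exo-trig mode with respect to the C=O bond. The new stereocentre C1 is controlled by the cis-fused dioxolane: with C11 anti to the C2–O bond, the carbonyl oxygen should point outwards, away from C3, so the C1 hydroxyl ends trans to the C2 oxygen. Chemoselectivity of the hydrogen transfer is secured by the substrate having a single, 1,1-disubstituted alkene, and proximity by the cis-1,3 placing of C3 and C11 on the cyclobutane face remote from the C8–C10 bridge and by the dioxolane that turns C1 back towards C11. The closure must outrun reduction of the tertiary radical, 1,5-hydrogen transfer from C3–H and silane reduction of the aldehyde, which is why the silane is added slowly at high dilution.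

Step 19
Reactants: 23 tricyclic C1 alcohol; 24 angelic acid
Product: 25 C1 angelate of 23 (acetonide and C8 ketal retained)
Conditions: 24, 2,4,6-Cl3C6H2COCl, Et3N, toluene, 25 °C; then 23, toluene, 80 °C
Reagents that add atoms: none
Why: Yamaguchi-type mixed-anhydride esterification run without DMAP, because nucleophilic catalysts isomerise angelates to tiglates; C1–OH is the only free hydroxyl, so regiochemistry is not in question.

Step 20
Reactants: 25 C1 angelate acetonide ketal
Product: 26 C1 angelate with free C2 and C3 hydroxyls and C8 ketone
Conditions: CF3CO2H/H2O (9:1), CH2Cl2, 0 °C → 25 °C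
Reagents that add atoms: water, O
Why: Acid hydrolysis removes the acetonide and the C8 dioxolane together, which avoids having to cleave one ketal selectively beside the other; the angelate ester is stable to aqueous acid.

Step 21
Reactants: 26 C1 angelate diol ketone
Product: 27 C1 angelate C2 acetate with free C3 hydroxyl
Conditions: AcCl (1.05 equiv), 2,4,6-collidine, CH2Cl2, −78 °C → −40 °C
Reagents that add atoms: acetyl chloride, CC(Cl)=O
Why: Kinetic acylation; C3–OH is neopentyl (next to the quaternary C4) and C2–OH is not, so the small acyl chloride at low temperature should take C2, and the weak hindered base limits acyl migration.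

Step 22
Reactants: 27 C2 acetate C3 alcohol; 24 angelic acid
Product: 28 CNP0197834.1 (C1 and C3 angelates, C2 acetate, C8 ketone)
Conditions: 24, 2,4,6-Cl3C6H2COCl, Et3N, toluene, 25 °C; then 27, toluene, 80 °C
Reagents that add atoms: none
Why: Mixed-anhydride angeloylation of the remaining hindered C3 hydroxyl under DMAP-free, non-alkoxide conditions chosen to limit tiglate formation and migration of the neighbouring C2 acetate.

**Compound list**

1 | 1,4-dioxaspiro[4.5]dec-6-en-8-one | O=C1C=CC2(OCCO2)CC1 | starting material
2 | (8S)-1,4-dioxaspiro[4.5]dec-6-en-8-ol | O[C@@H]1C=CC2(OCCO2)CC1 | intermediate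
3 | methyl (8S)-1,4-dioxaspiro[4.5]dec-6-en-8-yl carbonate | COC(=O)O[C@@H]1C=CC2(OCCO2)CC1 | intermediate
4 | ethyl 2-cyanopropanoate (racemic) | CCOC(=O)C(C)C#N | starting material
5 | ethyl 2-cyano-2-[(8S)-1,4-dioxaspiro[4.5]dec-6-en-8-yl]propanoate (both epimers at the quaternary carbon) | CCOC(=O)C(C)(C#N)[C@@H]1C=CC2(OCCO2)CC1 | intermediate
6 | 2-[(8S)-1,4-dioxaspiro[4.5]dec-6-en-8-yl]propanenitrile (both epimers at the nitrile α-carbon) | N#CC(C)[C@@H]1C=CC2(OCCO2)CC1 | intermediate
7 | 2-[6,7-epoxy-1,4-dioxaspiro[4.5]decan-8-yl]propanenitrile, oxirane trans to the cyanoethyl group | N#CC(C)[C@@H]1[C@H]2O[C@H]2C3(OCCO3)CC1 | intermediate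
8 | isopropenylmagnesium bromide | CC(=C)[Mg]Br | starting material
9 | 2-[6-hydroxy-7-(prop-1-en-2-yl)-1,4-dioxaspiro[4.5]decan-8-yl]propanenitrile (isopropenyl cis to the cyanoethyl group, hydroxyl trans to both) | N#CC(C)[C@@H]1[C@H](C(C)=C)[C@@H](O)C2(OCCO2)CC1 | intermediate
10 | 4-methylbenzenesulfonate of 9 | N#CC(C)[C@@H]1[C@H](C(C)=C)[C@@H](OS(=O)(=O)c2ccc(C)cc2)C3(OCCO3)CC1 | intermediate
11 | 6-methyl-7-(prop-1-en-2-yl)spiro[bicyclo[3.1.1]heptane-2,2'-[1,3]dioxolane]-6-carbonitrile (nitrile and isopropenyl on the cyclobutane face remote from the three-carbon bridge) | N#C[C@]1(C)[C@@H]2[C@@H]([C@H]1C3(OCCO3)CC2)C(C)=C | intermediate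
12 | 6-methyl-2-oxo-7-(prop-1-en-2-yl)bicyclo[3.1.1]heptane-6-carbonitrile | N#C[C@]1(C)[C@@H]2[C@@H]([C@H]1C(=O)CC2)C(C)=C | intermediate
13 | 6-methyl-7-(prop-1-en-2-yl)-2-(trimethylsilyloxy)bicyclo[3.1.1]hept-2-ene-6-carbonitrile | N#C[C@]1(C)[C@@H]2[C@@H]([C@H]1C(O[Si](C)(C)C)=CC2)C(C)=C | intermediate (not isolated)
14 | 6-methyl-2-oxo-7-(prop-1-en-2-yl)bicyclo[3.1.1]hept-3-ene-6-carbonitrile | N#C[C@]1(C)[C@@H]2[C@@H]([C@H]1C(=O)C=C2)C(C)=C | intermediate
15 | 4,6-dimethyl-2-oxo-7-(prop-1-en-2-yl)bicyclo[3.1.1]heptane-6-carbonitrile (C10 methyl towards the isopropenyl-bearing bridge) | N#C[C@]1(C)[C@@H]2[C@@H]([C@H]1C(=O)C[C@H]2C)C(C)=C | intermediate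
16 | 4,6-dimethyl-7-(prop-1-en-2-yl)spiro[bicyclo[3.1.1]heptane-2,2'-[1,3]dioxolane]-6-carbonitrile | N#C[C@]1(C)[C@@H]2[C@@H]([C@H]1C3(OCCO3)C[C@H]2C)C(C)=C | intermediate
17 | 4,6-dimethyl-7-(prop-1-en-2-yl)spiro[bicyclo[3.1.1]heptane-2,2'-[1,3]dioxolane]-6-carbaldehyde (Bc-carbaldehyde) | O=C[C@]1(C)[C@@H]2[C@@H]([C@H]1C3(OCCO3)C[C@H]2C)C(C)=C | intermediate
18 | (5R,6R)-5,6-dimethoxy-5,6-dimethyl-1,4-dioxan-2-one | O=C1CO[C@@](C)(OC)[C@](C)(OC)O1 | starting material
19 | (3S,5R,6R)-3-[(S)-hydroxy(Bc)methyl]-5,6-dimethoxy-5,6-dimethyl-1,4-dioxan-2-one | O=C1O[C@@](C)(OC)[C@](C)(OC)O[C@H]1[C@@H](O)[C@]2(C)[C@@H]3[C@@H]([C@H]2C4(OCCO4)C[C@H]3C)C(C)=C | intermediate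
20 | methyl (2S,3S)-2,3-dihydroxy-3-(Bc)propanoate | COC(=O)[C@@H](O)[C@@H](O)[C@]1(C)[C@@H]2[C@@H]([C@H]1C3(OCCO3)C[C@H]2C)C(C)=C | intermediate
21 | methyl (4S,5S)-2,2-dimethyl-5-(Bc)-1,3-dioxolane-4-carboxylate (cis) | COC(=O)[C@H]1OC(C)(C)O[C@H]1[C@]2(C)[C@@H]3[C@@H]([C@H]2C4(OCCO4)C[C@H]3C)C(C)=C | intermediate
22 | (4S,5S)-2,2-dimethyl-5-(Bc)-1,3-dioxolane-4-carbaldehyde (cis) | O=C[C@H]1OC(C)(C)O[C@H]1[C@]2(C)[C@@H]3[C@@H]([C@H]2C4(OCCO4)C[C@H]3C)C(C)=C | intermediate
23 | tricyclic C1 alcohol with C2/C3 acetonide and C8 ethylene ketal | O[C@@H]1[C@H]2OC(C)(C)O[C@H]2[C@]3(C)[C@@H]4[C@@H]([C@H]3C5(OCCO5)C[C@H]4C)C1(C)C | intermediate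
24 | angelic acid, (Z)-2-methylbut-2-enoic acid | C/C=C(/C)C(=O)O | starting material
25 | C1 angelate of 23 | C/C=C(/C)C(=O)O[C@@H]1[C@H]2OC(C)(C)O[C@H]2[C@]3(C)[C@@H]4[C@@H]([C@H]3C5(OCCO5)C[C@H]4C)C1(C)C | intermediate
26 | C1 angelate, C2 and C3 free hydroxyls, C8 ketone | C/C=C(/C)C(=O)O[C@@H]1[C@@H](O)[C@@H](O)[C@]2(C)[C@@H]3[C@@H]([C@H]2C(=O)C[C@H]3C)C1(C)C | intermediate
27 | C1 angelate, C2 acetate, C3 free hydroxyl, C8 ketone | C/C=C(/C)C(=O)O[C@@H]1[C@@H](OC(C)=O)[C@@H](O)[C@]2(C)[C@@H]3[C@@H]([C@H]2C(=O)C[C@H]3C)C1(C)C | intermediate
28 | CNP0197834.1 | C/C=C(/C)C(=O)O[C@@H]1[C@@H](OC(C)=O)[C@@H](OC(=O)/C(C)=C\C)[C@]2(C)[C@@H]3[C@@H]([C@H]2C(=O)C[C@H]3C)C1(C)C | target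

**Totals.** Total step count: 22. Longest linear sequence: 22 steps (1 → 28); compounds 4, 8, 18 and 24 enter as purchased reagents.

**Least certain steps**

**Step 18 (key step, proposed new method).**
- What may go wrong: the addition of the tertiary radical to the aldehyde is reversible, and β-scission of the hindered alkoxy radical may outrun its reduction. The radical may instead be reduced to an isopropyl group, or may take the hydrogen from C3–H. The silane may reduce the aldehyde. The aldehyde face may be attacked with the wrong sense; the brief already allows correction of C1 by oxidation and reduction.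
- Fallback, using known chemistry: from 22 to 23 by the hydrogen-atom-transfer-initiated, branch-selective coupling of 1,1-disubstituted alkenes with aldehydes that passes through an organochromium species. A cobalt salen hydride (Co(salen) catalyst with PhSiH3) delivers the hydrogen atom, the tertiary radical is captured by divalent chromium generated from CrCl3, and the tertiary alkylchromium adds to the aldehyde in an irreversible Nozaki–Hiyama-type two-electron step. This replaces the reversible radical addition by a polar carbonyl addition. It makes no new isolated compound (entry F0).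

**Step 8.**
- What may go wrong: substitution at C7 is slowed by the adjacent ketal carbon (steric and inductive retardation), which gives intermolecular alkylation or decomposition of the carbanion time to compete. The methyl and nitrile may also take the wrong positions on C4.
- Fallback: an epoxynitrile closure, setting out from 9 and returning at 12. The ketal of 9 is hydrolysed to the α-hydroxy ketone F1. Hydroxyl-directed reduction with NaBH(OAc)3 gives the trans-diol F2. The less hindered C8 hydroxyl is tosylated to the monotosylate F3. With KN(SiMe3)2 (2.2 equiv) the C7 alkoxide closes to the C7–C8 epoxide F4 (not isolated), and the nitrile anion opens it at C7 in the 4-exo-tet, trans-diaxial mode to the bicyclic C8 alcohol F5. Dess–Martin oxidation of F5 gives 12.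

**Step 5 (with step 6).**
- What may go wrong: a secondary allylic substituent gives only a modest facial bias in the epoxidation. In step 6 the Grignard reagent may deprotonate the carbon next to the nitrile, and the carbanion can then close on the epoxide in a 3-exo mode.
- Fallback: change the order, setting out from 5 and returning at 9. Compound 5, whose quaternary substituent is a stronger steric director and has no acidic C–H, is epoxidised to the epoxy cyano ester F6. F6 is opened with 8 and CuI to the hydroxy cyano ester F7. Krapcho dealkoxycarbonylation of F7 gives 9.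

**Step 14 (with the acid release in step 15).**
- What may go wrong: addition to the neopentyl aldehyde may be sluggish, the intrinsic facial preference of the chiral aldehyde may oppose the reagent and erode diastereoselectivity, and the C8 dioxolane may exchange during the methanolysis.
- Fallback: a route that builds C2 and C1 by oxidation of an alkene, setting out from 17 and returning at 22.
  - Vinylmagnesium bromide adds to 17 to give the allylic alcohols F8 (both C3 epimers).
  - Sharpless asymmetric epoxidation under kinetic-resolution conditions (Ti(OiPr)4, the matched dialkyl tartrate, t-BuOOH) touches only the allylic-alcohol alkene and converts the 3R epimer into the anti epoxy alcohol F9.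
  - Sodium benzenethiolate opens the terminal epoxide at C1 to the phenylthio diol F10, which is converted to the acetonide sulfide F11.
  - NaIO4 gives the sulfoxide F12, and a Pummerer rearrangement with trifluoroacetic anhydride and 2,6-lutidine gives the α-trifluoroacetoxy sulfide F13, which is hydrolysed at pH 7 to 22.

**Step 22 (with step 21).**
- What may go wrong: under the forcing conditions the C2 acetate may migrate to C3 and the freed C2 hydroxyl may then be angeloylated, giving the regioisomer. The angelate may isomerise to the tiglate. Discrimination between C2 and C3 in step 21 may be incomplete.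
- Fallback: put the acetate on last, setting out from 26 and returning at 28. The C2 hydroxyl of 26 is silylated selectively (Et3SiCl, imidazole) to the C2 triethylsilyl ether F14. F14 is angeloylated at C3 as in step 19, with no migrating acyl group present, to the bis-angelate silyl ether F15. HF·pyridine gives the bis-angelate C2 alcohol F16, which is acetylated (Ac2O, pyridine, DMAP) to 28.

## Further compounds

F0 | step 18 | none | none
F1 | step 8 | 2-[3-hydroxy-4-oxo-2-(prop-1-en-2-yl)cyclohexyl]propanenitrile (α-hydroxy ketone from 9) | N#CC(C)[C@@H]1[C@H](C(C)=C)[C@@H](O)C(=O)CC1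
F2 | step 8 | trans-C7,C8-diol | N#CC(C)[C@@H]1[C@H](C(C)=C)[C@@H](O)[C@H](O)CC1
F3 | step 8 | C8 mono-4-methylbenzenesulfonate of F2 | N#CC(C)[C@@H]1[C@H](C(C)=C)[C@@H](O)[C@H](OS(=O)(=O)c2ccc(C)cc2)CC1
F4 | step 8 | C7–C8 epoxide trans to the C5 arm | N#CC(C)[C@@H]1[C@H](C(C)=C)[C@H]2O[C@H]2CC1
F5 | step 8 | 2-hydroxy-6-methyl-7-(prop-1-en-2-yl)bicyclo[3.1.1]heptane-6-carbonitrile (bicyclic C8 alcohol) | N#C[C@]1(C)[C@@H]2[C@@H]([C@H]1[C@@H](O)CC2)C(C)=C
F6 | step 5 | ethyl 2-cyano-2-[6,7-epoxy-1,4-dioxaspiro[4.5]decan-8-yl]propanoate, oxirane trans to the side chain | CCOC(=O)C(C)(C#N)[C@@H]1[C@H]2O[C@H]2C3(OCCO3)CC1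
F7 | step 5 | ethyl 2-cyano-2-[6-hydroxy-7-(prop-1-en-2-yl)-1,4-dioxaspiro[4.5]decan-8-yl]propanoate | CCOC(=O)C(C)(C#N)[C@@H]1[C@H](C(C)=C)[C@@H](O)C2(OCCO2)CC1
F8 | step 14 | 1-(Bc)prop-2-en-1-ol (3R epimer shown) | C=C[C@@H](O)[C@]1(C)[C@@H]2[C@@H]([C@H]1C3(OCCO3)C[C@H]2C)C(C)=C
F9 | step 14 | anti epoxy alcohol, (Bc)(oxiran-2-yl)methanol | C1O[C@H]1[C@@H](O)[C@]2(C)[C@@H]3[C@@H]([C@H]2C4(OCCO4)C[C@H]3C)C(C)=C
F10 | step 14 | 1-(Bc)-3-(phenylthio)propane-1,2-diol (anti) | c1ccccc1SC[C@@H](O)[C@@H](O)[C@]2(C)[C@@H]3[C@@H]([C@H]2C4(OCCO4)C[C@H]3C)C(C)=C
F11 | step 14 | cis-acetonide of F10 | c1ccccc1SC[C@H]2OC(C)(C)O[C@H]2[C@]3(C)[C@@H]4[C@@H]([C@H]3C5(OCCO5)C[C@H]4C)C(C)=C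
F12 | step 14 | sulfoxide of F11 | O=S(c1ccccc1)C[C@H]2OC(C)(C)O[C@H]2[C@]3(C)[C@@H]4[C@@H]([C@H]3C5(OCCO5)C[C@H]4C)C(C)=C
F13 | step 14 | α-trifluoroacetoxy sulfide from F12 | FC(F)(F)C(=O)OC(Sc1ccccc1)[C@H]2OC(C)(C)O[C@H]2[C@]3(C)[C@@H]4[C@@H]([C@H]3C5(OCCO5)C[C@H]4C)C(C)=C
F14 | step 22 | C1 angelate, C2 triethylsilyl ether, C3 free hydroxyl, C8 ketone | C/C=C(/C)C(=O)O[C@@H]1[C@@H](O[Si](CC)(CC)CC)[C@@H](O)[C@]2(C)[C@@H]3[C@@H]([C@H]2C(=O)C[C@H]3C)C1(C)C
F15 | step 22 | C1 and C3 angelates, C2 triethylsilyl ether, C8 ketone | C/C=C(/C)C(=O)O[C@@H]1[C@@H](O[Si](CC)(CC)CC)[C@@H](OC(=O)/C(C)=C\C)[C@]2(C)[C@@H]3[C@@H]([C@H]2C(=O)C[C@H]3C)C1(C)C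
F16 | step 22 | C1 and C3 angelates, C2 free hydroxyl, C8 ketone | C/C=C(/C)C(=O)O[C@@H]1[C@@H](O)[C@@H](OC(=O)/C(C)=C\C)[C@]2(C)[C@@H]3[C@@H]([C@H]2C(=O)C[C@H]3C)C1(C)C
A1 | alternative 1 | bicyclo[4.1.1]oct-2-ene C8 acid with C1 4-methoxybenzyl ether and C10 tert-butyldimethylsilyl ether | COc1ccc(CO[C@@H]2C=C[C@]3(C)[C@@H](CO[Si](C)(C)C(C)(C)C)[C@@H]([C@@H]3C(=O)O)C2(C)C)cc1
A2 | alternative 2 | tricyclic C2 ketone with C1 tert-butyldimethylsilyl ether and C8 ethylene ketal | CC(C)(C)[Si](C)(C)O[C@@H]1C(=O)C[C@]2(C)[C@@H]3[C@@H]([C@H]2C4(OCCO4)C[C@H]3C)C1(C)C
A3 | alternative 3 | tricyclic C1 ketone with C8 ethylene ketal | O=C1CC[C@]2(C)[C@@H]3[C@@H]([C@H]2C4(OCCO4)C[C@H]3C)C1(C)C
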